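**Assumption:** isoflavanone (chroman-4-one) numbering is used (O1, C2, C3, C4=O; ring A = benzo ring, ring B = 3-aryl group, ring C = pyranone), and the given SMILES encodes 3R.

## Retrosynthetic overview

1. Prenyl groups last: 21 ⇐ double cross-metathesis of diallyl triol 20 ⇐ two aromatic Claisen ([3,3]) shifts, 5-O-allyl → C6 (the only free ortho site) and 4'-O-allyl → C3'.
2. Ring C is the only ring made (rings A and B are bought benzenoid pieces): C4–C4a by intramolecular Friedel–Crafts acylation of (R)-acid 13, O1–C2 earlier by Mitsunobu etherification with 3,5-bis(benzyloxy)phenol.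
3. Acid 13 ⇐ oxidative cleavage of the propenyl group of 10, whose inner carbon becomes C4.
4. C3 and the C2–C3 bond ⇐ Wittig–Still [2,3]-sigmatropic rearrangement of stannylmethyl ether 6, with 1,3-chirality transfer from the carbinol centre of bought (S)-but-3-yn-2-ol (that centre later leaves as acetaldehyde).
5. 6 ⇐ Sonogashira coupling, Lindlar reduction and O-alkylation from 1-bromo-4-tert-butoxybenzene.

## Route

**Step 1**
Reactants: 1 1-bromo-4-(tert-butoxy)benzene; 2 (S)-but-3-yn-2-ol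
Product: 3 (2S)-4-[4-(tert-butoxy)phenyl]but-3-yn-2-ol
Conditions: PdCl2(PPh3)2 (3 mol %), CuI (3 mol %), Et3N, 70 °C
Reagents that add atoms: none
Why: Sonogashira coupling joins ring B to the alkyne terminus under mild amine base, leaving the bought S carbinol centre untouched.

**Step 2**
Reactants: 3 (2S)-4-[4-(tert-butoxy)phenyl]but-3-yn-2-ol
Product: 4 (2S,3Z)-4-[4-(tert-butoxy)phenyl]but-3-en-2-ol
Conditions: H2 (1 atm), Pd/CaCO3 poisoned with Pb(OAc)2 (Lindlar catalyst), quinoline, EtOAc, rt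
Reagents that add atoms: none
Why: Lindlar semihydrogenation adds H2 syn to the alkyne and stops at the Z-alkene, the geometry that later enforces a single transition state; the carbinol centre is not involved.

**Step 3**
Reactants: 4 (2S,3Z)-4-[4-(tert-butoxy)phenyl]but-3-en-2-ol
Product: 6 tributyl({[(2S,3Z)-4-(4-tert-butoxyphenyl)but-3-en-2-yl]oxy}methyl)stannane, via potassium alkoxide 5 (not isolated)
Conditions: KH, THF, 0 °C; then Bu3SnCH2I, 0 °C → rt
Reagents that add atoms: tributyl(iodomethyl)stannane, CCCC[Sn](CCCC)(CCCC)CI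
Why: Williamson etherification of the potassium alkoxide with the primary iodide installs the tin–lithium exchange handle without touching the stereocentre or the Z-alkene.

**Step 4**
Reactants: 6 tributyl({[(2S,3Z)-4-(4-tert-butoxyphenyl)but-3-en-2-yl]oxy}methyl)stannane
Product: 8 (2R,3E)-2-[4-(tert-butoxy)phenyl]pent-3-en-1-ol, via alkoxymethyllithium 7 (not isolated)
Conditions: n-BuLi, THF, −78 °C; aq. NH4Cl
Reagents that add atoms: none
Why: Tin–lithium exchange gives an unstabilised α-alkoxy carbanion that undergoes the Wittig–Still [2,3]-sigmatropic rearrangement at −78 °C: the new C–C bond forms suprafacially at the aryl-bearing alkene carbon on the face from which the C–O bond leaves, and with the Z-alkene allylic 1,3-strain forces the carbinol H inside, so the 2S centre is relayed into the 2R benzylic centre and an E-propenyl group.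

**Step 5**
Reactants: 8 (2R,3E)-2-[4-(tert-butoxy)phenyl]pent-3-en-1-ol; 9 3,5-bis(benzyloxy)phenol
Product: 10 1,3-bis(benzyloxy)-5-{[(2R,3E)-2-(4-tert-butoxyphenyl)pent-3-en-1-yl]oxy}benzene
Conditions: PPh3, DIAD, THF, 0 °C → rt
Reagents that add atoms: none
Why: Mitsunobu etherification at the primary carbinol with the phenol forms the future O1–C2 bond; the adjacent stereocentre is not a reacting centre and has no acidic hydrogen.

**Step 6**
Reactants: 10 1,3-bis(benzyloxy)-5-{[(2R,3E)-2-(4-tert-butoxyphenyl)pent-3-en-1-yl]oxy}benzene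
Product: 13 (2R)-3-[3,5-bis(benzyloxy)phenoxy]-2-(4-tert-butoxyphenyl)propanoic acid, via diol 11 (not isolated), via aldehyde 12 (not isolated)
Conditions: OsO4 (2 mol %), NaIO4, THF/H2O, 0 °C → rt; crude aldehyde taken on at once: NaClO2, NaH2PO4, 2-methyl-2-butene, t-BuOH/H2O, 0 °C
Reagents that add atoms: osmium tetroxide, O=[Os](=O)(=O)=O; sodium periodate, [Na+].[O-]I(=O)(=O)=O; water, O; sodium chlorite, [Na+].[O-]Cl=O
Why: Lemieux–Johnson cleavage (OsO4-catalysed dihydroxylation, periodate glycol fission) of the only alkene, chosen over ozone to spare the electron-rich ring A, followed at once by buffered Pinnick oxidation, turns the propenyl group into the carboxyl carbon (future C4) with the stereocentre untouched.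

**Step 7**
Reactants: 13 (2R)-3-[3,5-bis(benzyloxy)phenoxy]-2-(4-tert-butoxyphenyl)propanoic acid
Product: 16 (3R)-7-(benzyloxy)-5-hydroxy-3-(4-hydroxyphenyl)chroman-4-one, via mixed anhydride 14 (not isolated), via protected isoflavanone 15 (not isolated)
Conditions: TFAA (1.2 equiv), CH2Cl2, 0 °C → rt; then TFA/CH2Cl2 (1:1), rt; aq. NaHCO3
Reagents that add atoms: none
Why: The mixed trifluoroacetic anhydride acylates the symmetric, strongly activated ring A ortho to the ether oxygen (both ortho sites are equivalent) in an intramolecular Friedel–Crafts acylation that closes ring C, and TFA then cleaves the tert-butyl ether and, through assistance by the peri carbonyl, only the 5-O-benzyl ether, all under acidic, base-free conditions that do not form the C3 enolate.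

**Step 8**
Reactants: 16 (3R)-7-(benzyloxy)-5-hydroxy-3-(4-hydroxyphenyl)chroman-4-one
Product: 17 (3R)-7-(benzyloxy)-5-(prop-2-en-1-yloxy)-3-[4-(prop-2-en-1-yloxy)phenyl]chroman-4-one
Conditions: allyl alcohol (3 equiv), PPh3, DIAD, THF, 0 °C → rt
Reagents that add atoms: allyl alcohol (prop-2-en-1-ol), C=CCO
Why: Double Mitsunobu O-allylation of the two free phenols (the chelated 5-OH reacts under these conditions) proceeds without added base, so C3 is not epimerised, and the 7-O-benzyl ether blocks the third oxygen.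

**Step 9**
Reactants: 17 (3R)-7-(benzyloxy)-5-(prop-2-en-1-yloxy)-3-[4-(prop-2-en-1-yloxy)phenyl]chroman-4-one
Product: 18 (3R)-7-(benzyloxy)-5-hydroxy-6-(prop-2-en-1-yl)-3-[4-(prop-2-en-1-yloxy)phenyl]chroman-4-one
Conditions: Eu(fod)3 (10 mol %; fod = 6,6,7,7,8,8,8-heptafluoro-2,2-dimethyloctane-3,5-dionate), CHCl3, 65 °C, sealed tube
Reagents that add atoms: none
Why: Eu(fod)3 chelates the C4 carbonyl and the 5-ether oxygen and catalyses the aromatic Claisen rearrangement ([3,3]-sigmatropic) of the 5-O-allyl group to C6, the only open ortho position (C4a is substituted), while the non-chelated 4'-allyl ether stays in place at this temperature.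

**Step 10**
Reactants: 18 (3R)-7-(benzyloxy)-5-hydroxy-6-(prop-2-en-1-yl)-3-[4-(prop-2-en-1-yloxy)phenyl]chroman-4-one
Product: 20 (3R)-5,7-dihydroxy-3-[4-hydroxy-3-(prop-2-en-1-yl)phenyl]-6-(prop-2-en-1-yl)chroman-4-one, via debenzylated allyl ether 19 (not isolated)
Conditions: BCl3 (6 equiv), C6HMe5 (4 equiv), CH2Cl2, −78 °C, then −78 → −20 °C; H2O
Reagents that add atoms: none
Why: BCl3 with pentamethylbenzene as benzyl-cation trap removes the 7-O-benzyl group at −78 °C, and on warming the BCl3-complexed 4'-allyl ether undergoes the charge-accelerated aromatic Claisen rearrangement ([3,3]-sigmatropic) to the equivalent ortho carbons (C3'), the low temperature and absence of base keeping C3 intact.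

**Step 11**
Reactants: 20 (3R)-5,7-dihydroxy-3-[4-hydroxy-3-(prop-2-en-1-yl)phenyl]-6-(prop-2-en-1-yl)chroman-4-one
Product: 21 (3R)-5,7-dihydroxy-3-[4-hydroxy-3-(3-methylbut-2-en-1-yl)phenyl]-6-(3-methylbut-2-en-1-yl)chroman-4-one
Conditions: second-generation Grubbs catalyst RuCl2(=CHPh)(PCy3)(H2IMes) (5 mol %), 2-methyl-2-butene/CH2Cl2, 40 °C, sealed
Reagents that add atoms: 2-methylbut-2-ene, CC=C(C)C
Why: Olefin cross-metathesis with excess 2-methyl-2-butene converts both terminal allyl groups into prenyl groups under neutral conditions that tolerate free phenols and do not touch C3.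

## Compound list

1 | 1-bromo-4-(tert-butoxy)benzene | CC(C)(C)Oc1ccc(Br)cc1 | starting material
2 | (S)-but-3-yn-2-ol | C[C@H](O)C#C | starting material
3 | (2S)-4-[4-(tert-butoxy)phenyl]but-3-yn-2-ol | C[C@H](O)C#Cc1ccc(OC(C)(C)C)cc1 | intermediate
4 | (2S,3Z)-4-[4-(tert-butoxy)phenyl]but-3-en-2-ol | C[C@H](O)/C=C\c1ccc(OC(C)(C)C)cc1 | intermediate
5 | potassium (2S,3Z)-4-[4-(tert-butoxy)phenyl]but-3-en-2-olate | C[C@H]([O-])/C=C\c1ccc(OC(C)(C)C)cc1.[K+] | intermediate (not isolated)
6 | tributyl({[(2S,3Z)-4-(4-tert-butoxyphenyl)but-3-en-2-yl]oxy}methyl)stannane | C[C@H](OC[Sn](CCCC)(CCCC)CCCC)/C=C\c1ccc(OC(C)(C)C)cc1 | intermediate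
7 | ({[(2S,3Z)-4-(4-tert-butoxyphenyl)but-3-en-2-yl]oxy}methyl)lithium | C[C@H](OC[Li])/C=C\c1ccc(OC(C)(C)C)cc1 | intermediate (not isolated)
8 | (2R,3E)-2-[4-(tert-butoxy)phenyl]pent-3-en-1-ol | OC[C@@H](c1ccc(OC(C)(C)C)cc1)/C=C/C | intermediate
9 | 3,5-bis(benzyloxy)phenol | Oc1cc(OCc2ccccc2)cc(OCc2ccccc2)c1 | starting material
10 | 1,3-bis(benzyloxy)-5-{[(2R,3E)-2-(4-tert-butoxyphenyl)pent-3-en-1-yl]oxy}benzene | C(Oc1cc(OCc2ccccc2)cc(OCc2ccccc2)c1)[C@@H](c1ccc(OC(C)(C)C)cc1)/C=C/C | intermediate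
11 | (2R)-1-[3,5-bis(benzyloxy)phenoxy]-2-(4-tert-butoxyphenyl)pentane-3,4-diol (syn-diol, two diastereomers at C3/C4) | C(Oc1cc(OCc2ccccc2)cc(OCc2ccccc2)c1)[C@@H](c1ccc(OC(C)(C)C)cc1)C(O)C(C)O | intermediate (not isolated)
12 | (2R)-3-[3,5-bis(benzyloxy)phenoxy]-2-(4-tert-butoxyphenyl)propanal | C(Oc1cc(OCc2ccccc2)cc(OCc2ccccc2)c1)[C@@H](c1ccc(OC(C)(C)C)cc1)C=O | intermediate (not isolated)
13 | (2R)-3-[3,5-bis(benzyloxy)phenoxy]-2-(4-tert-butoxyphenyl)propanoic acid | C(Oc1cc(OCc2ccccc2)cc(OCc2ccccc2)c1)[C@@H](c1ccc(OC(C)(C)C)cc1)C(=O)O | intermediate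
14 | (2R)-3-[3,5-bis(benzyloxy)phenoxy]-2-(4-tert-butoxyphenyl)propanoic trifluoroacetic anhydride | C(Oc1cc(OCc2ccccc2)cc(OCc2ccccc2)c1)[C@@H](c1ccc(OC(C)(C)C)cc1)C(=O)OC(=O)C(F)(F)F | intermediate (not isolated)
15 | (3R)-5,7-bis(benzyloxy)-3-(4-tert-butoxyphenyl)chroman-4-one | CC(C)(C)Oc1ccc([C@@H]2COc3cc(OCc4ccccc4)cc(OCc4ccccc4)c3C2=O)cc1 | intermediate (not isolated)
16 | (3R)-7-(benzyloxy)-5-hydroxy-3-(4-hydroxyphenyl)chroman-4-one | Oc1ccc([C@@H]2COc3cc(OCc4ccccc4)cc(O)c3C2=O)cc1 | intermediate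
17 | (3R)-7-(benzyloxy)-5-(prop-2-en-1-yloxy)-3-[4-(prop-2-en-1-yloxy)phenyl]chroman-4-one | C=CCOc1ccc([C@@H]2COc3cc(OCc4ccccc4)cc(OCC=C)c3C2=O)cc1 | intermediate
18 | (3R)-7-(benzyloxy)-5-hydroxy-6-(prop-2-en-1-yl)-3-[4-(prop-2-en-1-yloxy)phenyl]chroman-4-one | C=CCOc1ccc([C@@H]2COc3cc(OCc4ccccc4)c(CC=C)c(O)c3C2=O)cc1 | intermediate
19 | (3R)-5,7-dihydroxy-6-(prop-2-en-1-yl)-3-[4-(prop-2-en-1-yloxy)phenyl]chroman-4-one | C=CCOc1ccc([C@@H]2COc3cc(O)c(CC=C)c(O)c3C2=O)cc1 | intermediate (not isolated)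
20 | (3R)-5,7-dihydroxy-3-[4-hydroxy-3-(prop-2-en-1-yl)phenyl]-6-(prop-2-en-1-yl)chroman-4-one | C=CCc1cc([C@@H]2COc3cc(O)c(CC=C)c(O)c3C2=O)ccc1O | intermediate
21 | (3R)-5,7-dihydroxy-3-[4-hydroxy-3-(3-methylbut-2-en-1-yl)phenyl]-6-(3-methylbut-2-en-1-yl)chroman-4-one (CNP0206440.1) | CC(C)=CCc1cc([C@@H]2COc3cc(O)c(CC=C(C)C)c(O)c3C2=O)ccc1O | target

## Step count and risks

Total step count: 11. Longest linear sequence: 11 steps (1 or 2 → 21); fragment 9 is bought.

**Step 6.** Aldehyde 12 is α-aryl and β-aryloxy, so it can epimerise or lose the aryloxide, and chlorite-derived HOCl can chlorinate ring A. Fallback: set out from 10, dihydroxylate with OsO4 (cat.)/N-methylmorpholine N-oxide and isolate diol 11. Cleave 11 with NaIO4 on silica and run the filtrate directly into NaBH4/EtOH at 0 °C to give (2S)-3-[3,5-bis(benzyloxy)phenoxy]-2-(4-tert-butoxyphenyl)propan-1-ol F1, a configurationally robust alcohol on which the ee can be checked. Oxidise F1 with TEMPO (cat.)/PhI(OAc)2 in MeCN/H2O, which carries the alcohol through to the acid without a chlorine oxidant, and come back to the route at 13.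

**Step 7.** Prolonged TFA exposure may partly racemise C3 by acid-catalysed enolisation, and the two ether cleavages may not stop cleanly at the 7-O-benzyl stage. Fallback: set out from 13, cyclise with TFAA alone at 0 °C and isolate 15. Remove only the peri benzyl group by chelation with MgBr2·OEt2 (toluene/Et2O, 50 °C) to give (3R)-7-(benzyloxy)-3-(4-tert-butoxyphenyl)-5-hydroxychroman-4-one F2. Cleave the tert-butyl ether of F2 by a brief exposure to dilute TFA in CH2Cl2 at 0 °C and come back to the route at 16.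

**Step 10.** BCl3 may cleave the 4'-allyl ether instead of rearranging it, or the two events may not run cleanly in one flask. Fallback: set out from 18 and run the uncatalysed thermal aromatic Claisen rearrangement (degassed 1,2-dichlorobenzene, 180 °C, microwave, short time) to give (3R)-7-(benzyloxy)-5-hydroxy-3-[4-hydroxy-3-(prop-2-en-1-yl)phenyl]-6-(prop-2-en-1-yl)chroman-4-one F3. Debenzylate F3 in a separate operation held at −78 °C (BCl3, pentamethylbenzene, CH2Cl2) and come back to the route at 20; the ee should be checked after the heating.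

## Further compounds

F1 | step 6 | (2S)-3-[3,5-bis(benzyloxy)phenoxy]-2-(4-tert-butoxyphenyl)propan-1-ol | C(Oc1cc(OCc2ccccc2)cc(OCc2ccccc2)c1)[C@@H](c1ccc(OC(C)(C)C)cc1)CO
F2 | step 7 | (3R)-7-(benzyloxy)-3-(4-tert-butoxyphenyl)-5-hydroxychroman-4-one | CC(C)(C)Oc1ccc([C@@H]2COc3cc(OCc4ccccc4)cc(O)c3C2=O)cc1
F3 | step 10 | (3R)-7-(benzyloxy)-5-hydroxy-3-[4-hydroxy-3-(prop-2-en-1-yl)phenyl]-6-(prop-2-en-1-yl)chroman-4-one | C=CCc1cc([C@@H]2COc3cc(OCc4ccccc4)c(CC=C)c(O)c3C2=O)ccc1O
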